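The tetrahydrofuran ring (O1, C2 with pentyl, C3 with the ester oxygen, C4 methylene, C5 with the carbinol chain) is opened at C3–C4 and O1–C5. The three-atom unit O1–C2–C3 becomes a C,O-dianion, a C3 dithiane carbanion beside the C2 alkoxide, and C4–C5 comes from (S)-epichlorohydrin. In one operation the carbanion opens the epoxide (C3–C4), the epoxide re-forms one carbon further on, and the alkoxide closes the ring with inversion at C5 (O1–C5). The step exploits the 1,3-relation of O1 and C3 in the ring and fixes the 2,5-trans pattern; the dithiane later serves as the C3 ketone for cis-selective reduction and acylation.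

Key step: step 3

Remark: ring atoms are numbered O1, C2 (pentyl), C3 (ester), C4, C5 (side chain) throughout; compounds 1, 2, 6, 14 and 17 are assumed to be commercial.

Step 1
Reactants: 1 1,3-dithiane; 2 ethyl hexanoate
Product: 4 1-(1,3-dithian-2-yl)hexan-1-one, via 2-lithio-1,3-dithiane 3 (not isolated)
Conditions: 1 (2.0 equiv), n-BuLi (2.0 equiv), THF, −30 °C; 2 (1.0 equiv), −78 to −20 °C; H2O
Reagents that add atoms: none
Why: Corey–Seebach acylation of the lithiated dithiane by the ester; the second equivalent of 3 deprotonates the acidic acyl dithiane as it forms, which should prevent over-addition.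

Step 2
Reactants: 4 1-(1,3-dithian-2-yl)hexan-1-one
Product: 5 (1S)-1-(1,3-dithian-2-yl)hexan-1-ol
Conditions: (R)-1-methyl-3,3-diphenyltetrahydro-1H,3H-pyrrolo[1,2-c][1,3,2]oxazaborole (0.15 equiv), BH3·SMe2, THF, −20 °C; MeOH
Reagents that add atoms: none
Why: Corey–Bakshi–Shibata reduction; the branched dithianyl group acts as the large substituent and n-pentyl as the small one, so the (R)-oxazaborolidine should give the (S)-carbinol that becomes C2.

Step 3
Reactants: 5 (1S)-1-(1,3-dithian-2-yl)hexan-1-ol; 6 (S)-epichlorohydrin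
Product: 11 triethyl{[(1S,3R)-1-pentyl-2-oxa-6,10-dithiaspiro[4.5]decan-3-yl]methoxy}silane, via C,O-dilithio dianion 7 (not isolated), via chlorohydrin dialkoxide 8 (not isolated), via epoxy alkoxide 9 (not isolated), via cyclised lithium alkoxide 10 (not isolated)
Conditions: n-BuLi (2.2 equiv), TMEDA, THF, −30 to 0 °C; 6 (1.05 equiv), −78 °C to rt; DMPU, 45 °C; Et3SiCl, 0 °C
Reagents that add atoms: chlorotriethylsilane, CC[Si](Cl)(CC)CC
Why: Double deprotonation gives dianion 7, whose dithiane carbanion opens the epoxide of 6 at CH2 (C3–C4); chloro alkoxide 8 recloses to terminal epoxide 9, the C2 alkoxide opens it at C5 (O1–C5) to give 10, and 10 is silylated in the flask. This is a C,O-dianion/epihalohydrin cyclodialkylation (formal [3+2] annulation), assembled from the known opening–reclosure of epichlorohydrin by lithiated dithianes and the base-mediated cyclisation of 4,5-epoxy alkoxides. The tetrahydrofuran closes 5-exo-tet, favoured over the 6-endo path by the Baldwin trajectory and by the gem-disubstituent effect of the spiro dithiane. C5 is set by SN2 inversion of the relayed (S)-epoxide, whose configuration is carried unchanged from 6, and becomes (R); C2 comes from 5, so the ring is 2,5-trans. The step needs C- before O-alkylation (the carbanion is far more nucleophilic), attack at the epoxide and not at C–Cl (typical of lithium carbanions, and it fixes the sense at C5), and no β-elimination to a ketene dithioacetal, which the free alkoxide prevents because oxide is no leaving group.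

Step 4
Reactants: 11 triethyl{[(1S,3R)-1-pentyl-2-oxa-6,10-dithiaspiro[4.5]decan-3-yl]methoxy}silane
Product: 12 (2S,5R)-2-pentyl-5-{[(triethylsilyl)oxy]methyl}dihydrofuran-3(2H)-one
Conditions: MeI, CaCO3, MeCN/H2O (9:1), 45 °C
Reagents that add atoms: water, O
Why: Alkylative dithioketal hydrolysis; S-methylation makes sulfur a leaving group and water traps the thionium ion under buffered conditions that should spare the silyl ether and the epimerisable C2.

Step 5
Reactants: 12 (2S,5R)-2-pentyl-5-{[(triethylsilyl)oxy]methyl}dihydrofuran-3(2H)-one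
Product: 13 (2S,3S,5R)-2-pentyl-5-{[(triethylsilyl)oxy]methyl}tetrahydrofuran-3-ol
Conditions: Li[HB(s-Bu)3], THF, −78 °C; H2O
Reagents that add atoms: none
Why: Substrate-controlled reduction with a bulky hydride; attack on the ketone face anti to the adjacent C2 pentyl group should place the C3 hydroxyl cis to pentyl (3S).

Step 6
Reactants: 13 (2S,3S,5R)-2-pentyl-5-{[(triethylsilyl)oxy]methyl}tetrahydrofuran-3-ol; 14 tetradecanoyl chloride
Product: 15 (2S,3S,5R)-2-pentyl-5-{[(triethylsilyl)oxy]methyl}tetrahydrofuran-3-yl tetradecanoate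
Conditions: pyridine, 4-(dimethylamino)pyridine (0.1 equiv), CH2Cl2, 0 °C to rt
Reagents that add atoms: none
Why: Nucleophile-catalysed O-acylation of the secondary alcohol; C3 is not touched, so its configuration is retained.

Step 7
Reactants: 15 (2S,3S,5R)-2-pentyl-5-{[(triethylsilyl)oxy]methyl}tetrahydrofuran-3-yl tetradecanoate
Product: 16 (2S,3S,5R)-5-formyl-2-pentyltetrahydrofuran-3-yl tetradecanoate
Conditions: (COCl)2, DMSO, CH2Cl2, −78 to −40 °C; Et3N, −78 to 0 °C
Reagents that add atoms: none
Why: Swern oxidation applied directly to a primary triethylsilyl ether; the chlorosulfonium ion removes the silyl group as Et3SiCl and the alkoxysulfonium ylide collapses to the aldehyde, while the ester is inert and the low temperature should keep C5 from epimerising.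

Step 8
Reactants: 16 (2S,3S,5R)-5-formyl-2-pentyltetrahydrofuran-3-yl tetradecanoate; 17 9-bromonon-1-ene
Product: 19 (2S,3S,5R)-5-[(1R)-1-hydroxydec-9-en-1-yl]-2-pentyltetrahydrofuran-3-yl tetradecanoate, via non-8-en-1-ylmagnesium bromide 18 (not isolated)
Conditions: 17, Mg, Et2O, rt; 16, MgBr2·OEt2, CH2Cl2, −78 °C; H2O
Reagents that add atoms: none
Why: Chelation-controlled (Cram chelate) Grignard addition; magnesium bridges the aldehyde oxygen and ring O1 and the alkyl group adds from the face of the C5 hydrogen, which should give the threo (1R) carbinol, and the aldehyde reacts far faster than the ester at −78 °C.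

Compound list
1 | 1,3-dithiane | C1CSCSC1 | starting material
2 | ethyl hexanoate | CCCCCC(=O)OCC | starting material
3 | 2-lithio-1,3-dithiane | [Li]C1SCCCS1 | intermediate
4 | 1-(1,3-dithian-2-yl)hexan-1-one | CCCCCC(=O)C1SCCCS1 | intermediate
5 | (1S)-1-(1,3-dithian-2-yl)hexan-1-ol | CCCCC[C@H](O)C1SCCCS1 | intermediate
6 | (S)-epichlorohydrin, (2S)-2-(chloromethyl)oxirane | ClC[C@@H]1CO1 | starting material
7 | C,O-dilithio dianion of 5 (lithium alkoxide, 2-lithio dithiane) | CCCCC[C@H](O[Li])C1([Li])SCCCS1 | intermediate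
8 | dilithium salt of (1S)-1-{2-[(2S)-3-chloro-2-hydroxypropyl]-1,3-dithian-2-yl}hexan-1-ol | CCCCC[C@H](O[Li])C1(C[C@H](O[Li])CCl)SCCCS1 | intermediate
9 | lithium (1S)-1-{2-[(2S)-oxiran-2-ylmethyl]-1,3-dithian-2-yl}hexan-1-olate | CCCCC[C@H](O[Li])C1(C[C@H]2CO2)SCCCS1 | intermediate
10 | lithium [(1S,3R)-1-pentyl-2-oxa-6,10-dithiaspiro[4.5]decan-3-yl]methanolate | CCCCC[C@@H]1O[C@@H](CO[Li])CC12SCCCS2 | intermediate
11 | triethyl{[(1S,3R)-1-pentyl-2-oxa-6,10-dithiaspiro[4.5]decan-3-yl]methoxy}silane | CCCCC[C@@H]1O[C@@H](CO[Si](CC)(CC)CC)CC12SCCCS2 | intermediate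
12 | (2S,5R)-2-pentyl-5-{[(triethylsilyl)oxy]methyl}dihydrofuran-3(2H)-one | CCCCC[C@@H]1O[C@@H](CO[Si](CC)(CC)CC)CC1=O | intermediate
13 | (2S,3S,5R)-2-pentyl-5-{[(triethylsilyl)oxy]methyl}tetrahydrofuran-3-ol | CCCCC[C@@H]1O[C@@H](CO[Si](CC)(CC)CC)C[C@@H]1O | intermediate
14 | tetradecanoyl chloride | CCCCCCCCCCCCCC(=O)Cl | starting material
15 | (2S,3S,5R)-2-pentyl-5-{[(triethylsilyl)oxy]methyl}tetrahydrofuran-3-yl tetradecanoate | CCCCC[C@@H]1O[C@@H](CO[Si](CC)(CC)CC)C[C@@H]1OC(=O)CCCCCCCCCCCCC | intermediate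
16 | (2S,3S,5R)-5-formyl-2-pentyltetrahydrofuran-3-yl tetradecanoate | CCCCC[C@@H]1O[C@@H](C=O)C[C@@H]1OC(=O)CCCCCCCCCCCCC | intermediate
17 | 9-bromonon-1-ene | C=CCCCCCCCBr | starting material
18 | non-8-en-1-ylmagnesium bromide | C=CCCCCCCC[Mg]Br | intermediate
19 | (2S,3S,5R)-5-[(1R)-1-hydroxydec-9-en-1-yl]-2-pentyltetrahydrofuran-3-yl tetradecanoate | C=CCCCCCCC[C@@H](O)[C@H]1C[C@H](OC(=O)CCCCCCCCCCCCC)[C@H](CCCCC)O1 | target

Total step count: 8 steps. Longest linear sequence: 8 steps (1 to 4 to 5 to 11 to 12 to 13 to 15 to 16 to 19).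

Steps most likely to fail

Step 3. The second lithiation next to the alkoxide may stall, or chloride displacement and 6-endo closure may erode the configuration at C5. The fallback makes the two bonds in separate steps, setting out from 4 and returning at 11. The stabilised sodium anion of 4 (NaH, DMF) is C-alkylated by direct SN2 displacement on (R)-glycidyl 3-nitrobenzenesulfonate to give 1-{2-[(2S)-oxiran-2-ylmethyl]-1,3-dithian-2-yl}hexan-1-one F1. Reduction with BH3·SMe2 and the same (R)-oxazaborolidine should give (1S)-1-{2-[(2S)-oxiran-2-ylmethyl]-1,3-dithian-2-yl}hexan-1-ol F2. KOt-Bu in THF closes the ring 5-exo-tet with inversion to [(1S,3R)-1-pentyl-2-oxa-6,10-dithiaspiro[4.5]decan-3-yl]methanol F3, and Et3SiCl with imidazole gives 11.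

Step 8. Chelation control may be weak, so that attack from the other aldehyde face gives the erythro carbinol. The fallback sets C10 by hydride delivery instead; it sets out from 16 and returns at 19. The Grignard product, containing (2S,3S,5R)-5-[(1S)-1-hydroxydec-9-en-1-yl]-2-pentyltetrahydrofuran-3-yl tetradecanoate F4, is oxidised with Dess–Martin periodinane to (2S,3S,5R)-5-(dec-9-enoyl)-2-pentyltetrahydrofuran-3-yl tetradecanoate F5. Reduction with Li[HB(s-Bu)3] at −78 °C, by Felkin–Anh attack anti to the C5–O1 bond, should give the threo alcohol 19 without touching the ester.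

Step 7. Oxidative desilylation may be incomplete, or triethylamine may epimerise the α-alkoxy aldehyde at C5. The fallback separates deprotection from an amine-free oxidation; it sets out from 15 and returns at 16. HF·pyridine in THF gives (2S,3S,5R)-5-(hydroxymethyl)-2-pentyltetrahydrofuran-3-yl tetradecanoate F6, which is oxidised with PhI(OAc)2 and catalytic 2,2,6,6-tetramethylpiperidin-1-oxyl in CH2Cl2 to 16.

Further compounds
F1 | step 3 | 1-{2-[(2S)-oxiran-2-ylmethyl]-1,3-dithian-2-yl}hexan-1-one | CCCCCC(=O)C1(C[C@H]2CO2)SCCCS1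
F2 | step 3 | (1S)-1-{2-[(2S)-oxiran-2-ylmethyl]-1,3-dithian-2-yl}hexan-1-ol | CCCCC[C@H](O)C1(C[C@H]2CO2)SCCCS1
F3 | step 3 | [(1S,3R)-1-pentyl-2-oxa-6,10-dithiaspiro[4.5]decan-3-yl]methanol | CCCCC[C@@H]1O[C@@H](CO)CC12SCCCS2
F4 | step 8 | (2S,3S,5R)-5-[(1S)-1-hydroxydec-9-en-1-yl]-2-pentyltetrahydrofuran-3-yl tetradecanoate | C=CCCCCCCC[C@H](O)[C@H]1C[C@H](OC(=O)CCCCCCCCCCCCC)[C@H](CCCCC)O1
F5 | step 8 | (2S,3S,5R)-5-(dec-9-enoyl)-2-pentyltetrahydrofuran-3-yl tetradecanoate | C=CCCCCCCCC(=O)[C@H]1C[C@H](OC(=O)CCCCCCCCCCCCC)[C@H](CCCCC)O1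
F6 | step 7 | (2S,3S,5R)-5-(hydroxymethyl)-2-pentyltetrahydrofuran-3-yl tetradecanoate | CCCCC[C@@H]1O[C@@H](CO)C[C@@H]1OC(=O)CCCCCCCCCCCCC
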